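**Plan**

1. Cuts: after the four O–benzyl bonds, the apigenin pyranone (double-primed numbering) is opened at O1''–C2''. Its C2''–C3'' bond is then cut back to an aryl aldehyde and a 2-hydroxyacetophenone. Ring C of the 4'-methoxyflavone unit (unprimed) is cut at C4–C4a and then at O1–C2. The diaryl ether is cut at O–C4''', and the C8–O bond goes back to a formyl group.
2. Enabling feature: in ring A of the 4'-methoxyflavone unit, C4a lies ortho to C8a (which bears O1), ortho to C5–O and para to C7–O. With the aryloxy group on C8, C4a is the only unsubstituted carbon next to C8a, so an acyl group tethered through O1 can close ring C in one direction only and under mild activation.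
3. Forward order: phloroglucinaldehyde supplies ring A. Oxygen is placed on C8 by Baeyer–Villiger oxidation, the ether to ring B of the second unit is made by SNAr, O1–C2 by oxa-Michael addition to an arylpropiolate, and ring C by Friedel–Crafts acylation. Chalcone formation and oxidative cyclisation then build the second pyranone, and hydrogenolysis ends the route.
4. Stereochemistry: the target has no stereocentre, so only transient alkene geometry matters. The Z enol ether comes from anti addition, with E/Z convergence in the acidic ring closure. The E geometry of the chalcone vanishes on cyclisation.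

Key step: step 9

Assumption: the conjugate addition should give mainly the Z enol ether. Any E isomer is carried on unseparated, because both geometries converge in the ring closure.

**Step 1**
Reactants: 1 2,4,6-trihydroxybenzaldehyde
Product: 2 2,4-bis(benzyloxy)-6-hydroxybenzaldehyde
Conditions: BnBr (2.1 equiv), K2CO3 (2.2 equiv), DMF, 0 °C → rt
Reagents that add atoms: benzyl bromide, BrCc1ccccc1
Why: Williamson etherification; once the para hydroxyl and one of the two equivalent ortho hydroxyls have reacted, the last hydroxyl is hydrogen-bonded to the formyl oxygen and is too poor a nucleophile under carbonate conditions, so alkylation should stop at the dibenzyl ether.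

**Step 2**
Reactants: 2 2,4-bis(benzyloxy)-6-hydroxybenzaldehyde
Product: 3 2,4-bis(benzyloxy)-6-(methoxymethoxy)benzaldehyde
Conditions: NaH, MOMCl, THF–DMF, 0 °C → rt
Reagents that add atoms: chloromethyl methyl ether, COCCl
Why: Irreversible deprotonation breaks the chelate, and O-alkylation (acetal protection of a phenol) installs a group that is orthogonal to benzyl and stable to peracid, carbonate and heat.

**Step 3**
Reactants: 3 2,4-bis(benzyloxy)-6-(methoxymethoxy)benzaldehyde
Product: 5 2,4-bis(benzyloxy)-6-(methoxymethoxy)phenol, via aryl formate 4 (not isolated)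
Conditions: mCPBA, CH2Cl2, 0 °C → rt; then K2CO3 (cat.), MeOH, rt, Ar
Reagents that add atoms: 3-chloroperbenzoic acid (mCPBA), O=C(OO)c1cccc(Cl)c1
Why: Baeyer–Villiger oxidation (the peracid form of the Dakin reaction); the trialkoxyphenyl group migrates far better than hydride, and carbonate-catalysed methanolysis of the formate frees the phenol oxygen that becomes the C8 oxygen.

**Step 4**
Reactants: 5 2,4-bis(benzyloxy)-6-(methoxymethoxy)phenol; 6 4-fluorobenzaldehyde
Product: 7 4-[2,4-bis(benzyloxy)-6-(methoxymethoxy)phenoxy]benzaldehyde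
Conditions: K2CO3, DMF, 110 °C, Ar
Reagents that add atoms: none
Why: Nucleophilic aromatic substitution by addition–elimination; the para formyl group stabilises the Meisenheimer complex, fluoride is the best leaving group, and phenoxides with two ortho alkoxy groups are known to couple this way, with argon protecting the oxidation-prone phenoxide.

**Step 5**
Reactants: 7 4-[2,4-bis(benzyloxy)-6-(methoxymethoxy)phenoxy]benzaldehyde
Product: 8 4-[2,4-bis(benzyloxy)-6-hydroxyphenoxy]benzaldehyde, that is 3,5-bis(benzyloxy)-2-(4-formylphenoxy)phenol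
Conditions: 3 M aq HCl, MeOH–THF, 50 °C
Reagents that add atoms: none
Why: Acid-catalysed acetal hydrolysis removes only the methoxymethyl group, leaving the benzyl ethers, diaryl ether and aldehyde intact, while the methanol cosolvent and dilution keep the released formaldehyde solvated and away from the electron-rich ring.

**Step 6**
Reactants: 9 3-(4-methoxyphenyl)propiolic acid
Product: 10 methyl 3-(4-methoxyphenyl)prop-2-ynoate
Conditions: MeI, K2CO3, DMF, rt
Reagents that add atoms: iodomethane, CI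
Why: SN2 O-alkylation of the carboxylate at room temperature avoids the acid-catalysed alkyne hydration and the thermal decarboxylation to which electron-rich arylpropiolic acids are prone.

**Step 7**
Reactants: 8 3,5-bis(benzyloxy)-2-(4-formylphenoxy)phenol; 10 methyl 3-(4-methoxyphenyl)prop-2-ynoate
Product: 11 methyl (Z)-3-[3,5-bis(benzyloxy)-2-(4-formylphenoxy)phenoxy]-3-(4-methoxyphenyl)prop-2-enoate
Conditions: Cs2CO3 (0.3 equiv), DMF, 60 °C, Ar
Reagents that add atoms: none
Why: Base-catalysed oxa-Michael addition of a phenoxide to an arylpropiolate forms O1–C2; protonation of the allenolate anti to the incoming oxygen should favour the Z enol ether, and substoichiometric base at moderate temperature limits aryl migration between the neighbouring oxygens.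

**Step 8**
Reactants: 11 methyl (Z)-3-[3,5-bis(benzyloxy)-2-(4-formylphenoxy)phenoxy]-3-(4-methoxyphenyl)prop-2-enoate
Product: 12 (Z)-3-[3,5-bis(benzyloxy)-2-(4-formylphenoxy)phenoxy]-3-(4-methoxyphenyl)prop-2-enoic acid
Conditions: LiOH·H2O, THF–MeOH–H2O, rt → 40 °C; then 1 M HCl, 0 °C
Reagents that add atoms: lithium hydroxide, [Li+].[OH-]
Why: Ester saponification by acyl–oxygen cleavage; the hindered, donor-substituted β-carbon resists addition–elimination, and the non-enolisable aldehyde tolerates dilute hydroxide.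

**Step 9**
Reactants: 12 (Z)-3-[3,5-bis(benzyloxy)-2-(4-formylphenoxy)phenoxy]-3-(4-methoxyphenyl)prop-2-enoic acid
Product: 14 4-({5,7-bis(benzyloxy)-2-(4-methoxyphenyl)-4-oxo-4H-chromen-8-yl}oxy)benzaldehyde, via mixed trifluoroacetic anhydride 13 (not isolated)
Conditions: (CF3CO)2O (3 equiv), CH2Cl2 (0.01 M), 0 °C → rt; aq NaHCO3 work-up
Reagents that add atoms: trifluoroacetic anhydride, O=C(OC(=O)C(F)(F)F)C(F)(F)F (its CF3CO group appears in 13 only; 14 keeps none of its atoms)
Why: Trifluoroacetic anhydride turns acid 12 into the mixed anhydride 13, whose cinnamoyl carbonyl (an acylium equivalent) is attacked by C6 of the phenoxy ring, the future C4a; loss of trifluoroacetate and of the ring proton restores aromaticity and leaves the C4–C4a bond of the 4-pyranone. The closest known reaction type is the cyclisation of β-aryloxycinnamic acids, made from phenols and arylpropiolates, to flavones by intramolecular Friedel–Crafts acylation, together with anhydride-promoted acylation of phloroglucinol ethers. Ring C closes as a six-membered ring in the 6-exo-trig mode at the anhydride carbonyl (6-exo-dig if the free acylium ion is the electrophile), and no stereocentre is created. Regioselectivity is fixed by the substrate: of the two carbons flanking the O1-bearing carbon one carries the 4-formylphenoxy group, so only the other can be acylated, while the second free ring CH is para to O1 and beyond the reach of the three-atom tether. Chemoselectivity rests on the triple oxygen activation of the attacked carbon (ortho to O1 and to one benzyloxy group, para to the other), which lets a mild activator at high dilution suffice, so the benzyl ethers, the diaryl ether and the aldehyde (any addition of the anhydride to it is reversed by the aqueous work-up) should persist and intermolecular attack stays slow. Only the Z acid can reach the ring, and any E isomer should feed into it through reversible C2 protonation to the cation stabilised by the enol ether oxygen and the 4-methoxyphenyl group, its own alternative closure onto the anisyl ring (meta to methoxy) being unfavourable.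

**Step 10**
Reactants: 15 2',4',6'-trihydroxyacetophenone
Product: 16 1-[2,4-bis(benzyloxy)-6-hydroxyphenyl]ethanone
Conditions: BnBr (2.1 equiv), K2CO3 (2.2 equiv), DMF, rt → 50 °C
Reagents that add atoms: benzyl bromide, BrCc1ccccc1
Why: Williamson etherification that stops at the dibenzyl ether because the remaining hydroxyl is chelated to the acetyl oxygen, the standard entry to this chalcone building block.

**Step 11**
Reactants: 14 4-({5,7-bis(benzyloxy)-2-(4-methoxyphenyl)-4-oxo-4H-chromen-8-yl}oxy)benzaldehyde; 16 1-[2,4-bis(benzyloxy)-6-hydroxyphenyl]ethanone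
Product: 17 (E)-1-[2,4-bis(benzyloxy)-6-hydroxyphenyl]-3-[4-({5,7-bis(benzyloxy)-2-(4-methoxyphenyl)-4-oxo-4H-chromen-8-yl}oxy)phenyl]prop-2-en-1-one
Conditions: 50% aq KOH, EtOH–THF, rt, Ar; then 1 M HCl
Reagents that add atoms: none
Why: Claisen–Schmidt condensation of the only enolisable ketone with the only aldehyde, followed by E1cB dehydration, should give the conjugated E chalcone and form the C2''–C3'' bond, with room temperature sparing the existing pyranone.

**Step 12**
Reactants: 17 (E)-1-[2,4-bis(benzyloxy)-6-hydroxyphenyl]-3-[4-({5,7-bis(benzyloxy)-2-(4-methoxyphenyl)-4-oxo-4H-chromen-8-yl}oxy)phenyl]prop-2-en-1-one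
Product: 18 5,7-bis(benzyloxy)-8-{4-[5,7-bis(benzyloxy)-4-oxo-4H-chromen-2-yl]phenoxy}-2-(4-methoxyphenyl)-4H-chromen-4-one
Conditions: I2 (0.15 equiv), DMSO, 120 °C
Reagents that add atoms: none
Why: Iodine-catalysed oxidative cyclisation of a 2'-hydroxychalcone in DMSO (6-endo-trig attack of the phenol on the enone, α-iodination, loss of HI, reoxidation of HI by DMSO) closes O1''–C2'', and any incidental loss of a peri benzyl group is harmless because all four are removed next.

**Step 13**
Reactants: 18 5,7-bis(benzyloxy)-8-{4-[5,7-bis(benzyloxy)-4-oxo-4H-chromen-2-yl]phenoxy}-2-(4-methoxyphenyl)-4H-chromen-4-one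
Product: 19 5,7-dihydroxy-8-[4-(5,7-dihydroxy-4-oxo-4H-chromen-2-yl)phenoxy]-2-(4-methoxyphenyl)-4H-chromen-4-one (CNP0295851.0)
Conditions: H2 (1 atm), 10% Pd/C, THF–MeOH, rt
Reagents that add atoms: none
Why: Catalytic hydrogenolysis cleaves the four benzyl aryl ethers, while the methyl ether, the diaryl ether and the pyranone double bonds (part of aromatic vinylogous ester systems) are not touched at atmospheric pressure.

**Compound list**

1 | 2,4,6-trihydroxybenzaldehyde | O=Cc1c(O)cc(O)cc1O | starting material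
2 | 2,4-bis(benzyloxy)-6-hydroxybenzaldehyde | O=Cc1c(O)cc(OCc2ccccc2)cc1OCc1ccccc1 | intermediate
3 | 2,4-bis(benzyloxy)-6-(methoxymethoxy)benzaldehyde | O=Cc1c(OCOC)cc(OCc2ccccc2)cc1OCc1ccccc1 | intermediate
4 | 2,4-bis(benzyloxy)-6-(methoxymethoxy)phenyl formate | O=COc1c(OCOC)cc(OCc2ccccc2)cc1OCc1ccccc1 | intermediate
5 | 2,4-bis(benzyloxy)-6-(methoxymethoxy)phenol | Oc1c(OCOC)cc(OCc2ccccc2)cc1OCc1ccccc1 | intermediate
6 | 4-fluorobenzaldehyde | O=Cc1ccc(F)cc1 | starting material
7 | 4-[2,4-bis(benzyloxy)-6-(methoxymethoxy)phenoxy]benzaldehyde | O=Cc1ccc(Oc2c(OCOC)cc(OCc3ccccc3)cc2OCc2ccccc2)cc1 | intermediate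
8 | 4-[2,4-bis(benzyloxy)-6-hydroxyphenoxy]benzaldehyde | O=Cc1ccc(Oc2c(O)cc(OCc3ccccc3)cc2OCc2ccccc2)cc1 | intermediate
9 | 3-(4-methoxyphenyl)propiolic acid | COc1ccc(C#CC(=O)O)cc1 | starting material
10 | methyl 3-(4-methoxyphenyl)prop-2-ynoate | COC(=O)C#Cc1ccc(OC)cc1 | intermediate
11 | methyl (Z)-3-[3,5-bis(benzyloxy)-2-(4-formylphenoxy)phenoxy]-3-(4-methoxyphenyl)prop-2-enoate | COC(=O)/C=C(/c1ccc(OC)cc1)Oc1cc(OCc2ccccc2)cc(OCc2ccccc2)c1Oc1ccc(C=O)cc1 | intermediate
12 | (Z)-3-[3,5-bis(benzyloxy)-2-(4-formylphenoxy)phenoxy]-3-(4-methoxyphenyl)prop-2-enoic acid | O=C(O)/C=C(/c1ccc(OC)cc1)Oc1cc(OCc2ccccc2)cc(OCc2ccccc2)c1Oc1ccc(C=O)cc1 | intermediate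
13 | (Z)-3-[3,5-bis(benzyloxy)-2-(4-formylphenoxy)phenoxy]-3-(4-methoxyphenyl)prop-2-enoic trifluoroacetic anhydride | O=C(OC(=O)C(F)(F)F)/C=C(/c1ccc(OC)cc1)Oc1cc(OCc2ccccc2)cc(OCc2ccccc2)c1Oc1ccc(C=O)cc1 | intermediate
14 | 4-({5,7-bis(benzyloxy)-2-(4-methoxyphenyl)-4-oxo-4H-chromen-8-yl}oxy)benzaldehyde | COc1ccc(-c2cc(=O)c3c(OCc4ccccc4)cc(OCc4ccccc4)c(Oc4ccc(C=O)cc4)c3o2)cc1 | intermediate
15 | 2',4',6'-trihydroxyacetophenone | CC(=O)c1c(O)cc(O)cc1O | starting material
16 | 1-[2,4-bis(benzyloxy)-6-hydroxyphenyl]ethanone | CC(=O)c1c(O)cc(OCc2ccccc2)cc1OCc1ccccc1 | intermediate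
17 | (E)-1-[2,4-bis(benzyloxy)-6-hydroxyphenyl]-3-[4-({5,7-bis(benzyloxy)-2-(4-methoxyphenyl)-4-oxo-4H-chromen-8-yl}oxy)phenyl]prop-2-en-1-one | COc1ccc(-c2cc(=O)c3c(OCc4ccccc4)cc(OCc4ccccc4)c(Oc4ccc(/C=C/C(=O)c5c(O)cc(OCc6ccccc6)cc5OCc5ccccc5)cc4)c3o2)cc1 | intermediate
18 | 5,7-bis(benzyloxy)-8-{4-[5,7-bis(benzyloxy)-4-oxo-4H-chromen-2-yl]phenoxy}-2-(4-methoxyphenyl)-4H-chromen-4-one | COc1ccc(-c2cc(=O)c3c(OCc4ccccc4)cc(OCc4ccccc4)c(Oc4ccc(-c5cc(=O)c6c(OCc7ccccc7)cc(OCc7ccccc7)cc6o5)cc4)c3o2)cc1 | intermediate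
19 | 5,7-dihydroxy-8-[4-(5,7-dihydroxy-4-oxo-4H-chromen-2-yl)phenoxy]-2-(4-methoxyphenyl)-4H-chromen-4-one | COc1ccc(-c2cc(=O)c3c(O)cc(O)c(Oc4ccc(-c5cc(=O)c6c(O)cc(O)cc6o5)cc4)c3o2)cc1 | target

**Step count**

Total step count: 13.
Longest linear sequence: 11 steps (1–5, 7–9, 11–13).

**Steps most likely to fail**

**Step 7 (oxa-Michael addition).**
- The addition may be slow. The 4-methoxyphenyl group lowers the electrophilicity of the alkyne β-carbon, and the phenoxide is flanked by the aryloxy group.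
- At the temperature then needed, the formyl-activated ring can migrate from its oxygen to the neighbouring phenoxide. This is a Smiles rearrangement through a five-membered spiro Meisenheimer complex, and it would destroy the C8 placement of the ether.
- The fallback removes that activation before the phenoxide is generated. Setting out from 8, acetalisation with ethylene glycol (p-TsOH cat., toluene, Dean–Stark) should give 3,5-bis(benzyloxy)-2-[4-(1,3-dioxolan-2-yl)phenoxy]phenol F1, whose ether-linked ring no longer accepts nucleophiles.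
- F1 can then be added to 10 under forcing conditions (K2CO3, DMF, 100 °C) to give methyl (Z)-3-{3,5-bis(benzyloxy)-2-[4-(1,3-dioxolan-2-yl)phenoxy]phenoxy}-3-(4-methoxyphenyl)prop-2-enoate F2.
- Brief treatment with 1 M HCl in THF at rt removes the acetal and rejoins the route at 11.

**Step 9 (key ring closure).**
- The acid-activated aldehyde may condense with the still electron-rich ring of a second molecule.
- That ring may be trifluoroacetylated.
- Benzyl groups may be lost or migrate under acid.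
- The enol ether may be cleaved by protonolysis before it closes.
- The fallback keeps the same C4–C4a closure but runs the six operations in another order, so that no aldehyde is present when the acid is activated. Setting out from 7 and 16, Claisen–Schmidt condensation (KOH, EtOH–THF, rt) should give (E)-1-[2,4-bis(benzyloxy)-6-hydroxyphenyl]-3-{4-[2,4-bis(benzyloxy)-6-(methoxymethoxy)phenoxy]phenyl}prop-2-en-1-one F3.
- Oxidative cyclisation with I2 in pyridine at 100 °C, a basic medium that spares the acetal, should give 5,7-bis(benzyloxy)-2-{4-[2,4-bis(benzyloxy)-6-(methoxymethoxy)phenoxy]phenyl}-4H-chromen-4-one F4.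
- Aqueous HCl in MeOH–THF should then free 5,7-bis(benzyloxy)-2-{4-[2,4-bis(benzyloxy)-6-hydroxyphenoxy]phenyl}-4H-chromen-4-one F5.
- Carbonate-catalysed addition to 10 should give methyl (Z)-3-[3,5-bis(benzyloxy)-2-{4-[5,7-bis(benzyloxy)-4-oxo-4H-chromen-2-yl]phenoxy}phenoxy]-3-(4-methoxyphenyl)prop-2-enoate F6.
- LiOH should give (Z)-3-[3,5-bis(benzyloxy)-2-{4-[5,7-bis(benzyloxy)-4-oxo-4H-chromen-2-yl]phenoxy}phenoxy]-3-(4-methoxyphenyl)prop-2-enoic acid F7.
- Trifluoroacetic anhydride in dilute CH2Cl2 should convert F7 into (Z)-3-[3,5-bis(benzyloxy)-2-{4-[5,7-bis(benzyloxy)-4-oxo-4H-chromen-2-yl]phenoxy}phenoxy]-3-(4-methoxyphenyl)prop-2-enoic trifluoroacetic anhydride F8. This closes onto the single free ortho carbon and rejoins the route at 18.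

**Step 11 (Claisen–Schmidt condensation).**
- Hydroxide may attack C2 of the existing pyranone, with ring opening and retro-Claisen fragmentation.
- The large aldehyde may be too poorly soluble for full conversion.
- The fallback builds the second pyranone by acyl transfer with a non-nucleophilic base. Setting out from 14, Pinnick oxidation (NaClO2, NaH2PO4, 2-methyl-2-butene, t-BuOH–THF–H2O) should give 4-({5,7-bis(benzyloxy)-2-(4-methoxyphenyl)-4-oxo-4H-chromen-8-yl}oxy)benzoic acid F9.
- Esterification with 16 (EDC·HCl, DMAP, CH2Cl2) should give 2-acetyl-3,5-bis(benzyloxy)phenyl 4-({5,7-bis(benzyloxy)-2-(4-methoxyphenyl)-4-oxo-4H-chromen-8-yl}oxy)benzoate F10.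
- Baker–Venkataraman rearrangement (LiN(SiMe3)2, THF, −78 → 0 °C) should give 1-[2,4-bis(benzyloxy)-6-hydroxyphenyl]-3-[4-({5,7-bis(benzyloxy)-2-(4-methoxyphenyl)-4-oxo-4H-chromen-8-yl}oxy)phenyl]propane-1,3-dione F11.
- Cyclodehydration (p-TsOH, toluene, 80 °C) rejoins the route at 18, bypassing 17 and step 12.

**Further compounds**

F1 | step 7 | 3,5-bis(benzyloxy)-2-[4-(1,3-dioxolan-2-yl)phenoxy]phenol | Oc1cc(OCc2ccccc2)cc(OCc2ccccc2)c1Oc1ccc(C2OCCO2)cc1
F2 | step 7 | methyl (Z)-3-{3,5-bis(benzyloxy)-2-[4-(1,3-dioxolan-2-yl)phenoxy]phenoxy}-3-(4-methoxyphenyl)prop-2-enoate | COC(=O)/C=C(/c1ccc(OC)cc1)Oc1cc(OCc2ccccc2)cc(OCc2ccccc2)c1Oc1ccc(C2OCCO2)cc1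
F3 | step 9 | (E)-1-[2,4-bis(benzyloxy)-6-hydroxyphenyl]-3-{4-[2,4-bis(benzyloxy)-6-(methoxymethoxy)phenoxy]phenyl}prop-2-en-1-one | COCOc1cc(OCc2ccccc2)cc(OCc2ccccc2)c1Oc1ccc(/C=C/C(=O)c2c(O)cc(OCc3ccccc3)cc2OCc2ccccc2)cc1
F4 | step 9 | 5,7-bis(benzyloxy)-2-{4-[2,4-bis(benzyloxy)-6-(methoxymethoxy)phenoxy]phenyl}-4H-chromen-4-one | COCOc1cc(OCc2ccccc2)cc(OCc2ccccc2)c1Oc1ccc(-c2cc(=O)c3c(OCc4ccccc4)cc(OCc4ccccc4)cc3o2)cc1
F5 | step 9 | 5,7-bis(benzyloxy)-2-{4-[2,4-bis(benzyloxy)-6-hydroxyphenoxy]phenyl}-4H-chromen-4-one | Oc1cc(OCc2ccccc2)cc(OCc2ccccc2)c1Oc1ccc(-c2cc(=O)c3c(OCc4ccccc4)cc(OCc4ccccc4)cc3o2)cc1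
F6 | step 9 | methyl (Z)-3-[3,5-bis(benzyloxy)-2-{4-[5,7-bis(benzyloxy)-4-oxo-4H-chromen-2-yl]phenoxy}phenoxy]-3-(4-methoxyphenyl)prop-2-enoate | COC(=O)/C=C(/c1ccc(OC)cc1)Oc1cc(OCc2ccccc2)cc(OCc2ccccc2)c1Oc1ccc(-c2cc(=O)c3c(OCc4ccccc4)cc(OCc4ccccc4)cc3o2)cc1
F7 | step 9 | (Z)-3-[3,5-bis(benzyloxy)-2-{4-[5,7-bis(benzyloxy)-4-oxo-4H-chromen-2-yl]phenoxy}phenoxy]-3-(4-methoxyphenyl)prop-2-enoic acid | O=C(O)/C=C(/c1ccc(OC)cc1)Oc1cc(OCc2ccccc2)cc(OCc2ccccc2)c1Oc1ccc(-c2cc(=O)c3c(OCc4ccccc4)cc(OCc4ccccc4)cc3o2)cc1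
F8 | step 9 | (Z)-3-[3,5-bis(benzyloxy)-2-{4-[5,7-bis(benzyloxy)-4-oxo-4H-chromen-2-yl]phenoxy}phenoxy]-3-(4-methoxyphenyl)prop-2-enoic trifluoroacetic anhydride | O=C(OC(=O)C(F)(F)F)/C=C(/c1ccc(OC)cc1)Oc1cc(OCc2ccccc2)cc(OCc2ccccc2)c1Oc1ccc(-c2cc(=O)c3c(OCc4ccccc4)cc(OCc4ccccc4)cc3o2)cc1
F9 | step 11 | 4-({5,7-bis(benzyloxy)-2-(4-methoxyphenyl)-4-oxo-4H-chromen-8-yl}oxy)benzoic acid | COc1ccc(-c2cc(=O)c3c(OCc4ccccc4)cc(OCc4ccccc4)c(Oc4ccc(C(=O)O)cc4)c3o2)cc1
F10 | step 11 | 2-acetyl-3,5-bis(benzyloxy)phenyl 4-({5,7-bis(benzyloxy)-2-(4-methoxyphenyl)-4-oxo-4H-chromen-8-yl}oxy)benzoate | COc1ccc(-c2cc(=O)c3c(OCc4ccccc4)cc(OCc4ccccc4)c(Oc4ccc(C(=O)Oc5cc(OCc6ccccc6)cc(OCc6ccccc6)c5C(C)=O)cc4)c3o2)cc1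
F11 | step 11 | 1-[2,4-bis(benzyloxy)-6-hydroxyphenyl]-3-[4-({5,7-bis(benzyloxy)-2-(4-methoxyphenyl)-4-oxo-4H-chromen-8-yl}oxy)phenyl]propane-1,3-dione | COc1ccc(-c2cc(=O)c3c(OCc4ccccc4)cc(OCc4ccccc4)c(Oc4ccc(C(=O)CC(=O)c5c(O)cc(OCc6ccccc6)cc5OCc5ccccc5)cc4)c3o2)cc1
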